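2.19 mM of free X, against 20 mM charged, is the balance level: the [X] at which X goes to L as fast as it goes into pairing with itself, with the whole catalyst counted as L. Dividing one rate by the other drops time out, so the share of X that reaches L, its selectivity, is the balance level over the balance level plus [X]. The next run hangs on that share.

| flask | E | X | G | time | remark |
|---|---|---|---|---|---|
| ash | 0.010 M | 0.0200 M | 1.0 mM | 15 min | everything together in a closed stirred flask, run for 15 min |
| elm | 0.010 M (fed, over 12.0 min) | 0.0200 M | 1.0 mM | 15 min | all but E at the start; E goes in evenly over 12.0 min, the run ends at 15 min |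
| alder | 0.010 M | 0.0200 M | 1.0 mM |  | a single well-mixed tank run continuously and read at steady state, 15 min in it on average |
| larch | 0.010 M | 0.0200 M (fed, over 12.0 min) | 1.0 mM | 15 min | all but X at the start; X goes in evenly over 12.0 min, the run ends at 15 min |

    E + G ⇌ E.G (K1 = 39.8 M⁻¹, k1 = 25.3 M⁻¹ s⁻¹)
    E.G → L (k2 = 0.684 s⁻¹)
    X + L → X.L (k3 = 2.15 M⁻¹ s⁻¹)
    X.L ⇌ G + Z (K4 = 0.0053 M, k4 = 0.326 s⁻¹)
    2 X → X2 (k5 = 0.490 M⁻¹ s⁻¹)

- the set-up with the highest amount of Z at the outlet or at the end, in percent of the E put in ("none" if the first two lie within 2 percentage points) (ash / elm / alder / larch / none)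
- amount of Z at the outlet or at the end, in percent of the E put in, ash
- amount of Z at the outlet or at the end, in percent of the E put in, elm
- amount of Z at the outlet or at the end, in percent of the E put in, alder
- amount of Z at the outlet or at the end, in percent of the E put in, larch

Ash starts with [X] at 20 mM, far above the balance level, and summing the share as [X] falls gives at most 50.8% of E as Z. Elm has the same X at the start, so it is given no better figure. Larch feeds X at 1.67 mM min⁻¹, and feed balanced against both losses holds [X] near 4.34 mM. The share is then 33.6%, which on the whole charge of X reckons to a ceiling near 67.2% of E. Alder, where X also leaves with the outflow, reckons to [X] near 3.38 mM and a ceiling near 65.4% of E. The choice is larch, but its reckoned gap over alder is 1.8 percentage points against a margin of 2 points.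

The forecast named larch, with ash 41%, elm 24%, alder 52% and larch 56%, on the ground that “dosing holds X near 4.4 mM”. Its larch figure is lower than the ceiling reckoned here.

The simulation gives larch: ash 39.0%, elm 23.1%, alder 49.9%, larch 56.1%, each inside the forecast's range. Larch stands 6.2 points above alder.

In ash, free X was down to 6.16% of its charge by 7.50 min, with Z at 32.4%, and Z reached 39.0% at the end. In larch, X stood at 22.0% of its charge at 7.50 min while L held 82.9% of the catalyst. Those values put the balance level at 1.82 mM and the share at 29.2%, and that share of 7.50 min, laid over the X no longer free at the end, reckons to 52.6% of E.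

A neighbour of larch charged with 6.0 × 10⁻⁴ M of G reckons to a balance level of 1.32 mM, [X] near 4.71 mM during the feed and a share of 21.9%, which gives a ceiling near 43.7% of E. That flask gave 37.5%, with 56.9% of its E still E.

(All constants belong to no real substance, and the outcome is calculated.)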